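**Retrosynthetic overview**
1. Eudesmagnolol ⇒ SEM ether 28 ⇒ bis(benzyl bromide) 27 (both allyl groups by a double sp3–sp2 Stille vinylation) ⇒ dialdehyde 24 (C11–OH by late oxymercuration of the isopropenyl group).
2. 24 ⇒ dinitrile 22 ⇒ Suzuki–Miyaura union of aryl bromide 18 with boronate 21; 18 ⇒ SNAr of the C4 alkoxide of eudesm-11-en-4α-ol 15 on 3-bromo-4-fluorobenzonitrile (tertiary alkyl aryl ether).
3. 15 ⇒ (+)-α-cyperone 8: trans ring fusion by Li/NH3, C4–O by Rubottom oxidation anti to the C10 methyl, C3 deoxygenation by Barton–McCombie.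
4. 8 ⇒ (+)-dihydrocarvone + ethyl vinyl ketone: the key C1–C10 bond is made by an intermolecular, auxiliary-controlled Michael addition, followed by aldol condensation.
5. Ring order: ring B (chiral pool) → ring A (Michael/aldol) → aryl ring 1 through oxygen (SNAr) → aryl ring 2 (Suzuki).

Assumption: eudesmane numbering is used for the terpene part (C4 = carbinol carbon carrying C15, C5/C10 = ring fusion, C10 carries C14, C7 carries C11–C13; α = face opposite the C10 methyl), and commercial (+)-dihydrocarvone is used as its usual mixture of C2 epimers, which converge in step 1.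

**Route**

Step 1
Reactants: 1 (+)-dihydrocarvone [(2R,5R)-2-methyl-5-(prop-1-en-2-yl)cyclohexan-1-one]; 2 (R)-(+)-1-phenylethylamine
Product: 3 N-[(R)-1-phenylethyl] ketimine of dihydrocarvone (5R; C2 epimers/enamine tautomers)
Conditions: toluene, reflux, Dean–Stark, 24 h
Reagents that add atoms: none
Why: Reversible ketimine condensation driven by azeotropic removal of water; the C2 epimers of 1 converge because C2 becomes the enamine carbon in step 2, while C5 (the future C7) is untouched.

Step 2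
Reactants: 3 ketimine; 4 ethyl vinyl ketone (pent-1-en-3-one)
Product: 6 (2S,5R)-2-methyl-2-(3-oxopentyl)-5-(prop-1-en-2-yl)cyclohexan-1-one, via Michael-adduct ketimine 5 (not isolated)
Conditions: 4 (1.5 equiv), THF, 40 °C, 3 d; then 10% aq. AcOH, rt, 2 h
Reagents that add atoms: water, O
Why: Auxiliary-controlled (d'Angelo-type) intermolecular Michael addition in which the more substituted secondary enamine tautomer of 3 adds to 4 through a compact aza-ene-like transition state, the (R)-1-phenylethyl group steering the enone so that the new quaternary centre is S (future C10 methyl cis to the isopropenyl group), after which mild aqueous acid hydrolyses the imine.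

Step 3
Reactants: 6 diketone
Product: 8 (+)-α-cyperone [(4aS,7R)-1,4a-dimethyl-7-(prop-1-en-2-yl)-4,4a,5,6,7,8-hexahydronaphthalen-2(3H)-one; eudesma-4,11-dien-3-one], via aldol ketol 7 (not isolated)
Conditions: NaOMe, MeOH, rt → 50 °C
Reagents that add atoms: none
Why: Intramolecular aldol condensation (second half of a Robinson annulation) closes ring A and dehydrates to the tetrasubstituted enone without touching C7 or the non-enolisable C10.

Step 4
Reactants: 8 (+)-α-cyperone
Product: 10 3-(trimethylsilyloxy)-5αH-eudesma-3,11-diene (trans-fused), via lithium enolate 9 (not isolated)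
Conditions: Li (2.2 equiv), t-BuOH (1.0 equiv), NH3(l)/THF, −78 °C; isoprene; evaporate NH3; then Me3SiCl, Et3N, THF, −78 → 0 °C
Reagents that add atoms: chlorotrimethylsilane, C[Si](C)(C)Cl
Why: Dissolving-metal (Birch-type) enone reduction protonates C5 axially to give the trans ring fusion (5αH) and leaves the regiodefined C3–C4 enolate, which is trapped on oxygen as the silyl enol ether, the isolated isopropenyl group not being reduced.

Step 5
Reactants: 10 silyl enol ether
Product: 12 4α-hydroxy-5αH-eudesm-11-en-3-one (4β-methyl), via 4α-silyloxy ketone 11 (not isolated)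
Conditions: mCPBA (1.05 equiv), NaHCO3, CH2Cl2, −20 °C; then Et3N·3HF, THF, rt
Reagents that add atoms: mCPBA (3-chloroperoxybenzoic acid), O=C(OO)c1cccc(Cl)c1
Why: Rubottom oxidation in which mCPBA epoxidises the electron-rich silyl enol ether far faster than the 1,1-disubstituted alkene and from the α face anti to the axial C10 methyl, so that after 1,4-silyl shift and desilylation C4 carries α-OH and β-CH3.

Step 6
Reactants: 12 α-hydroxy ketone
Product: 13 5αH-eudesm-11-ene-3β,4α-diol
Conditions: NaBH4, MeOH, 0 °C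
Reagents that add atoms: none
Why: Hydride reduction of the hindered ketone (axial attack, mainly the equatorial 3β-alcohol); the C3 configuration is irrelevant because this oxygen is removed in step 8.

Step 7
Reactants: 13 diol
Product: 14 3β-(phenoxythiocarbonyloxy)-5αH-eudesm-11-en-4α-ol
Conditions: PhOC(S)Cl (1.3 equiv), pyridine, CH2Cl2, 0 °C → rt
Reagents that add atoms: O-phenyl chlorothionoformate, S=C(Cl)Oc1ccccc1
Why: Chemoselective thioacylation in which only the secondary C3 hydroxyl reacts, the tertiary C4 hydroxyl being too hindered and the trans-diequatorial arrangement disfavouring a cyclic thionocarbonate.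

Step 8
Reactants: 14 thionocarbonate
Product: 15 5αH-eudesm-11-en-4α-ol [selin-11-en-4α-ol; (1R,4aR,7R,8aR)-1,4a-dimethyl-7-(prop-1-en-2-yl)decahydronaphthalen-1-ol]
Conditions: Bu3SnH (1.5 equiv), AIBN (0.2 equiv), toluene, 100 °C
Reagents that add atoms: none
Why: Barton–McCombie radical deoxygenation replaces the C3 thionocarbonate by hydrogen without affecting the tertiary alcohol, the isopropenyl group or any stereocentre.

Step 9
Reactants: 15 eudesm-11-en-4α-ol; 16 3-bromo-4-fluorobenzonitrile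
Product: 18 3-bromo-4-[(5αH-eudesm-11-en-4α-yl)oxy]benzonitrile, via potassium alkoxide 17 (not isolated)
Conditions: KH (1.2 equiv), THF, 0 °C → rt; then 16 (1.3 equiv), THF, rt → 55 °C
Reagents that add atoms: none
Why: Nucleophilic aromatic substitution (addition–elimination) in which the tertiary potassium alkoxide displaces fluoride activated by the para nitrile and ortho bromine, and since the terpene C4–O bond is never broken the 4α configuration is retained.

Step 10
Reactants: 19 3-bromo-4-hydroxybenzonitrile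
Product: 20 3-bromo-4-{[2-(trimethylsilyl)ethoxy]methoxy}benzonitrile
Conditions: SEMCl, iPr2NEt, CH2Cl2, 0 °C → rt
Reagents that add atoms: 2-(trimethylsilyl)ethoxymethyl chloride, C[Si](C)(C)CCOCCl
Why: O-Alkylation of the acidic cyanophenol gives a base-, hydride- and palladium-stable SEM ether that is later removed with fluoride, i.e. without acid that would ionise the tertiary alkyl aryl ether.

Step 11
Reactants: 20 SEM-protected bromophenol
Product: 21 4-{[2-(trimethylsilyl)ethoxy]methoxy}-3-(4,4,5,5-tetramethyl-1,3,2-dioxaborolan-2-yl)benzonitrile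
Conditions: B2pin2, PdCl2(dppf) (3 mol %), KOAc, 1,4-dioxane, 90 °C
Reagents that add atoms: bis(pinacolato)diboron, CC1(C)OB(OC1(C)C)B1OC(C)(C)C(C)(C)O1
Why: Miyaura borylation of the aryl bromide, to which nitrile and SEM ether are inert under the mild acetate base.

Step 12
Reactants: 18 aryl bromide; 21 aryl boronate
Product: 22 6-[(5αH-eudesm-11-en-4α-yl)oxy]-6'-{[2-(trimethylsilyl)ethoxy]methoxy}biphenyl-3,3'-dicarbonitrile
Conditions: Pd(OAc)2 (5 mol %), SPhos (10 mol %), K3PO4, toluene/H2O (10:1), 90 °C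
Reagents that add atoms: none
Why: Suzuki–Miyaura coupling in which the bulky electron-rich SPhos ligand allows coupling at the hindered bis-ortho-oxygenated biaryl axis while nitriles and the isopropenyl group are spectators.

Step 13
Reactants: 22 dinitrile
Product: 24 6-[(5αH-eudesm-11-en-4α-yl)oxy]-6'-{[2-(trimethylsilyl)ethoxy]methoxy}biphenyl-3,3'-dicarbaldehyde, via bis(aluminium aldimine) 23 (not isolated)
Conditions: iBu2AlH (2.6 equiv), toluene, −78 → −40 °C; then 1 M aq. tartaric acid, 0 °C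
Reagents that add atoms: water, O
Why: Partial reduction of both nitriles with iBu2AlH stops at the N-aluminio aldimines at low temperature, and mildly acidic hydrolysis releases the dialdehyde.

Step 14
Reactants: 24 dialdehyde
Product: 26 [6-{[11-hydroxy-5αH-eudesman-4α-yl]oxy}-6'-{[2-(trimethylsilyl)ethoxy]methoxy}biphenyl-3,3'-diyl]dimethanol, via organomercurial 25 (not isolated)
Conditions: Hg(OAc)2 (1.2 equiv), THF/H2O (1:1), rt; then 3 M NaOH, NaBH4 (excess), 0 °C
Reagents that add atoms: water, O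
Why: Markovnikov oxymercuration–demercuration hydrates the only alkene at C11 while the aldehyde-deactivated arenes resist mercuration, and the NaBH4 used for demercuration simultaneously reduces both aldehydes to benzylic alcohols.

Step 15
Reactants: 26 triol
Product: 27 2-{4α-[(3,3'-bis(bromomethyl)-6'-{[2-(trimethylsilyl)ethoxy]methoxy}biphenyl-6-yl)oxy]-5αH-eudesman-11-yl} tertiary alcohol (bis-benzylic bromide)
Conditions: CBr4 (2.4 equiv), PPh3 (2.4 equiv), CH2Cl2, 0 °C; used crude
Reagents that add atoms: carbon tetrabromide, BrC(Br)(Br)Br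
Why: Appel reaction converts the two primary benzylic alcohols into bromides under neutral conditions, the hindered tertiary C11 alcohol being unreactive at 0 °C.

Step 16
Reactants: 27 bis(benzyl bromide)
Product: 28 2'-O-SEM-eudesmagnolol
Conditions: Bu3SnCH=CH2 (2.6 equiv), Pd(PPh3)4 (5 mol %), toluene, 80 °C
Reagents that add atoms: tributyl(vinyl)stannane, C=C[Sn](CCCC)(CCCC)CCCC
Why: Twofold Stille (Migita–Kosugi–Stille) coupling of the benzylic bromides with a vinylstannane forms both allyl groups under neutral conditions that leave the SEM ether, tertiary alcohol and tertiary ether untouched.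

Step 17
Reactants: 28 2'-O-SEM-eudesmagnolol
Product: 29 eudesmagnolol
Conditions: Bu4NF (5 equiv), THF/DMPU (4:1), 60 °C; aq. NH4Cl work-up
Reagents that add atoms: none
Why: Fluoride-induced SEM cleavage (attack at silicon, loss of ethene and formaldehyde) frees the phenol under non-acidic conditions, so the acid-labile tertiary aryl ether and the allyl groups survive.

**Compound list**
1 | (+)-dihydrocarvone, (2R,5R)-2-methyl-5-(prop-1-en-2-yl)cyclohexan-1-one (commercial material also contains the 2S epimer) | C[C@@H]1CC[C@@H](C(C)=C)CC1=O | starting material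
2 | (R)-(+)-1-phenylethylamine | C[C@@H](N)c1ccccc1 | starting material
3 | N-[(R)-1-phenylethyl] ketimine of dihydrocarvone (5R; C2 epimers) | C[C@@H](N=C1C[C@H](C(C)=C)CCC1C)c1ccccc1 | intermediate
4 | ethyl vinyl ketone (pent-1-en-3-one) | C=CC(=O)CC | starting material
5 | Michael-adduct ketimine, (R)-1-phenylethyl imine of 6 | CCC(=O)CC[C@]1(C)CC[C@@H](C(C)=C)CC1=N[C@H](C)c1ccccc1 | intermediate
6 | (2S,5R)-2-methyl-2-(3-oxopentyl)-5-(prop-1-en-2-yl)cyclohexan-1-one | CCC(=O)CC[C@]1(C)CC[C@@H](C(C)=C)CC1=O | intermediate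
7 | aldol ketol, 5-hydroxyeudesm-11-en-3-one (7R,10S-derived; C4/C5 epimers) | CC1C(=O)CC[C@]2(C)CC[C@@H](C(C)=C)CC12O | intermediate
8 | (+)-α-cyperone, (4aS,7R)-eudesma-4,11-dien-3-one | O=C1CC[C@]2(C)CC[C@@H](C(C)=C)CC2=C1C | intermediate
9 | lithium 5αH-eudesma-3,11-dien-3-olate (trans-fused) | CC1=C([O-])CC[C@]2(C)CC[C@@H](C(C)=C)C[C@H]21.[Li+] | intermediate
10 | 3-(trimethylsilyloxy)-5αH-eudesma-3,11-diene | CC1=C(O[Si](C)(C)C)CC[C@]2(C)CC[C@@H](C(C)=C)C[C@H]21 | intermediate
11 | 4α-(trimethylsilyloxy)-5αH-eudesm-11-en-3-one | C[Si](C)(C)O[C@]1(C)C(=O)CC[C@]2(C)CC[C@@H](C(C)=C)C[C@H]21 | intermediate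
12 | 4α-hydroxy-5αH-eudesm-11-en-3-one (4β-methyl) | O[C@]1(C)C(=O)CC[C@]2(C)CC[C@@H](C(C)=C)C[C@H]21 | intermediate
13 | 5αH-eudesm-11-ene-3β,4α-diol | O[C@]1(C)[C@@H](O)CC[C@]2(C)CC[C@@H](C(C)=C)C[C@H]21 | intermediate
14 | 3β-(phenoxythiocarbonyloxy)-5αH-eudesm-11-en-4α-ol | O[C@]1(C)[C@@H](OC(=S)Oc3ccccc3)CC[C@]2(C)CC[C@@H](C(C)=C)C[C@H]21 | intermediate
15 | 5αH-eudesm-11-en-4α-ol (selin-11-en-4α-ol), (1R,4aR,7R,8aR)-1,4a-dimethyl-7-(prop-1-en-2-yl)decahydronaphthalen-1-ol | O[C@]1(C)CCC[C@]2(C)CC[C@@H](C(C)=C)C[C@H]21 | intermediate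
16 | 3-bromo-4-fluorobenzonitrile | N#Cc1ccc(F)c(Br)c1 | starting material
17 | potassium 4α-alkoxide of 15 | [K+].[O-][C@]1(C)CCC[C@]2(C)CC[C@@H](C(C)=C)C[C@H]21 | intermediate
18 | 3-bromo-4-[(5αH-eudesm-11-en-4α-yl)oxy]benzonitrile | N#Cc1ccc(O[C@]2(C)CCC[C@]3(C)CC[C@@H](C(C)=C)C[C@H]32)c(Br)c1 | intermediate
19 | 3-bromo-4-hydroxybenzonitrile | N#Cc1ccc(O)c(Br)c1 | starting material
20 | 3-bromo-4-{[2-(trimethylsilyl)ethoxy]methoxy}benzonitrile | N#Cc1ccc(OCOCC[Si](C)(C)C)c(Br)c1 | intermediate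
21 | 4-{[2-(trimethylsilyl)ethoxy]methoxy}-3-(4,4,5,5-tetramethyl-1,3,2-dioxaborolan-2-yl)benzonitrile | N#Cc1ccc(OCOCC[Si](C)(C)C)c(B2OC(C)(C)C(C)(C)O2)c1 | intermediate
22 | 6-[(5αH-eudesm-11-en-4α-yl)oxy]-6'-(SEM-oxy)biphenyl-3,3'-dicarbonitrile | N#Cc1ccc(O[C@]2(C)CCC[C@]3(C)CC[C@@H](C(C)=C)C[C@H]32)c(-c2cc(C#N)ccc2OCOCC[Si](C)(C)C)c1 | intermediate
23 | bis(N-diisobutylaluminio aldimine) of 24 | CC(C)C[Al](CC(C)C)N=Cc1ccc(O[C@]2(C)CCC[C@]3(C)CC[C@@H](C(C)=C)C[C@H]32)c(-c2cc(C=N[Al](CC(C)C)CC(C)C)ccc2OCOCC[Si](C)(C)C)c1 | intermediate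
24 | 6-[(5αH-eudesm-11-en-4α-yl)oxy]-6'-(SEM-oxy)biphenyl-3,3'-dicarbaldehyde | O=Cc1ccc(O[C@]2(C)CCC[C@]3(C)CC[C@@H](C(C)=C)C[C@H]32)c(-c2cc(C=O)ccc2OCOCC[Si](C)(C)C)c1 | intermediate
25 | 12-(acetoxymercurio)-11-hydroxy derivative of 24 (C11 epimers) | O=Cc1ccc(O[C@]2(C)CCC[C@]3(C)CC[C@@H](C(C)(O)C[Hg]OC(C)=O)C[C@H]32)c(-c2cc(C=O)ccc2OCOCC[Si](C)(C)C)c1 | intermediate
26 | triol: 4α-O-aryl cryptomeridiol with 3,3'-bis(hydroxymethyl)-6'-(SEM-oxy)biphenyl-6-yl as aryl group | OCc1ccc(O[C@]2(C)CCC[C@]3(C)CC[C@@H](C(C)(C)O)C[C@H]32)c(-c2cc(CO)ccc2OCOCC[Si](C)(C)C)c1 | intermediate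
27 | corresponding 3,3'-bis(bromomethyl) compound (C11–OH free) | BrCc1ccc(O[C@]2(C)CCC[C@]3(C)CC[C@@H](C(C)(C)O)C[C@H]32)c(-c2cc(CBr)ccc2OCOCC[Si](C)(C)C)c1 | intermediate
28 | 2'-O-SEM-eudesmagnolol | C=CCc1ccc(OCOCC[Si](C)(C)C)c(-c2cc(CC=C)ccc2O[C@]2(C)CCC[C@]3(C)CC[C@@H](C(C)(C)O)C[C@H]32)c1 | intermediate
29 | eudesmagnolol, 4α-O-(5,5'-diallyl-2'-hydroxybiphenyl-2-yl) ether of cryptomeridiol, (4R,5R,7R,10R) | C=CCc1ccc(O)c(-c2cc(CC=C)ccc2O[C@]2(C)CCC[C@]3(C)CC[C@@H](C(C)(C)O)C[C@H]32)c1 | target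

**Summary**
Total step count: 17. Longest linear sequence: 15 steps (steps 1–9 and 12–17, from 1 to 29); steps 10–11 prepare boronate 21.

Three steps most likely to fail:

Step 2 (diastereoselectivity at C10; the auxiliary must override the intrinsic axial-attack preference of the dihydrocarvone enamine, and the enone can polymerise). Fallback, setting out from 1 and coming back at 8, using substrate control instead of auxiliary control: HBr in AcOH adds to the isopropenyl group to give (2R,5R)-5-(2-bromopropan-2-yl)-2-methylcyclohexan-1-one F1. KOH in MeOH closes the cyclopropane to (1S,6R)-2-carone F2, whose gem-dimethylcyclopropane blocks the β face. A KOH/EtOH Robinson annulation with 4 therefore gives the β-cyclopropane-fused enone 6,11-cycloeudesm-4-en-3-one F3 with the natural C10 configuration. HCl in EtOH opens the vinylogous cyclopropyl ketone to 11-chloroeudesm-4-en-3-one F4, and NaOAc in hot AcOH eliminates HCl to give 8.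

Step 9 (SNAr of a hindered tertiary alkoxide next to an ortho bromine). Fallback, setting out from 15 and coming back at 18, replacing addition–elimination by ligand coupling at iodine: the sodium alkoxide of 15 (NaH, toluene) is arylated at rt–50 °C with (2-bromo-4-cyanophenyl)(2,4,6-trimethoxyphenyl)iodonium tosylate F5. F5 is prepared in one pot from commercial 3-bromo-4-iodobenzonitrile (mCPBA, TsOH·H2O, MeCN, then 1,3,5-trimethoxybenzene). Only the electron-poor, ortho-substituted aryl group is transferred, and steric crowding at the arene does not slow this mechanism.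

Step 16 (double benzylic Stille on the labile dibromide 27; possible homocoupling or allyl-to-propenyl isomerisation). Fallback, setting out from 26 and coming back at 28, avoiding benzylic halides and tin: MnO2 in CH2Cl2 oxidises the two benzylic alcohols to the 11-hydroxy dialdehyde F6. Excess CH2=CHMgBr in THF at −78 °C gives the bis(1-arylallyl alcohol) F7 as a diastereomer mixture. ClCO2Me/pyridine gives the bis(methyl carbonate) F8, the tertiary alcohol staying free. Tsuji formate hydrogenolysis (Pd(OAc)2, PBu3, HCO2NH4, dioxane, 80 °C) delivers hydride to the benzylic terminus of each π-allyl intermediate to give the two terminal allyl groups of 28.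

**Further compounds**
F1 | step 2 | (2R,5R)-5-(2-bromopropan-2-yl)-2-methylcyclohexan-1-one | C[C@@H]1CC[C@@H](C(C)(C)Br)CC1=O
F2 | step 2 | (1S,6R)-3,7,7-trimethylbicyclo[4.1.0]heptan-2-one (2-carone; C3 epimerisable) | CC1CC[C@@H]2[C@H](C1=O)C2(C)C
F3 | step 2 | 6,11-cycloeudesm-4-en-3-one (β-cyclopropane; 10β-methyl) | O=C1CC[C@]2(C)CC[C@@H]3[C@H](C2=C1C)C3(C)C
F4 | step 2 | 11-chloroeudesm-4-en-3-one (7R,10S) | O=C1CC[C@]2(C)CC[C@@H](C(C)(C)Cl)CC2=C1C
F5 | step 9 | (2-bromo-4-cyanophenyl)(2,4,6-trimethoxyphenyl)iodonium 4-methylbenzenesulfonate | N#Cc1ccc([I+]c2c(OC)cc(OC)cc2OC)c(Br)c1.Cc1ccc(S(=O)(=O)[O-])cc1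
F6 | step 16 | 6-{[11-hydroxy-5αH-eudesman-4α-yl]oxy}-6'-(SEM-oxy)biphenyl-3,3'-dicarbaldehyde | O=Cc1ccc(O[C@]2(C)CCC[C@]3(C)CC[C@@H](C(C)(C)O)C[C@H]32)c(-c2cc(C=O)ccc2OCOCC[Si](C)(C)C)c1
F7 | step 16 | 3,3'-bis(1-hydroxyprop-2-en-1-yl) analogue of F6 (carbinol epimers) | C=CC(O)c1ccc(O[C@]2(C)CCC[C@]3(C)CC[C@@H](C(C)(C)O)C[C@H]32)c(-c2cc(C(O)C=C)ccc2OCOCC[Si](C)(C)C)c1
F8 | step 16 | bis(methyl carbonate) of F7 | C=CC(OC(=O)OC)c1ccc(O[C@]2(C)CCC[C@]3(C)CC[C@@H](C(C)(C)O)C[C@H]32)c(-c2cc(C(OC(=O)OC)C=C)ccc2OCOCC[Si](C)(C)C)c1
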